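**Retrosynthetic overview**
- The strategy rests on ring A: C1 (bonded to the ketone carbon C7), C2-OH, C3-Cl, C4-OMe, C5-H, C6-OMe. It is an acylphloroglucinol whose C2 to C6 carbons, with Cl and the C4 methoxy group already in place, correspond atom for atom to C2 to C6 of a 3-chloro-4-methoxy-2-pyrone (lactone carbonyl = C2, ring oxygen = oxygen on C6).
- Key disconnection: the C1–C2 bond of ring A. A 6-(aroylmethyl)pyrone is opened by Mg(OMe)2 in methanol and its side-chain CH2 closes onto the released ester carbon (Claisen). Ring A is the only ring formed; ring B is bought as the orsellinaldehyde and the pyrone ring is consumed.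
- The pyrone precursor is cut at the CH2–C(O)Ar bond: vinylogous aldol of the lithiated 3-chloro-4-methoxy-6-methylpyrone with the ring B aldehyde (4-O-MOM, 2-O-methyl), then oxidation of the carbinol.
- Endgame: site-selective O-methylation of the C6-OH through the bis-phenoxide, then acid removal of the MOM ether.

Key step: step 6

Assumption: alcohol 7 is made and used as the racemate, because its only stereocentre is removed by the oxidation in step 5 and the target has no stereocentre.

**Step 1**
Reactants: 1 2,4-dihydroxy-6-methylbenzaldehyde
Product: 2 2-hydroxy-4-(methoxymethoxy)-6-methylbenzaldehyde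
Conditions: MOMCl (1.1 equiv), K2CO3, acetone, 0 °C to rt
Reagents that add atoms: chloromethyl methyl ether, COCCl
Why: Williamson-type O-alkylation should take place at the 4-OH, which is the more acidic hydroxyl (para to the formyl group) and is not tied up in the hydrogen bond to the aldehyde that deactivates the 2-OH.

**Step 2**
Reactants: 2 2-hydroxy-4-(methoxymethoxy)-6-methylbenzaldehyde
Product: 3 2-methoxy-4-(methoxymethoxy)-6-methylbenzaldehyde
Conditions: MeI, K2CO3, DMF, 40 °C
Reagents that add atoms: iodomethane, CI
Why: Williamson methylation of the remaining chelated phenol should go to completion under carbonate in a dipolar aprotic solvent, and the aldehyde and the MOM acetal are inert to these conditions.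

**Step 3**
Reactants: 4 4-methoxy-6-methyl-2H-pyran-2-one
Product: 5 3-chloro-4-methoxy-6-methyl-2H-pyran-2-one
Conditions: NCS, AcOH, 50 °C
Reagents that add atoms: N-chlorosuccinimide, O=C1CCC(=O)N1Cl
Why: Electrophilic halogenation of a 4-methoxy-2-pyrone should occur at C3, the enol-ether β-carbon next to the lactone carbonyl and the most nucleophilic ring position, as in the well-known C3 bromination of this pyrone.

**Step 4**
Reactants: 5 3-chloro-4-methoxy-6-methyl-2H-pyran-2-one; 3 2-methoxy-4-(methoxymethoxy)-6-methylbenzaldehyde
Product: 7 rac-3-chloro-6-{2-hydroxy-2-[2-methoxy-4-(methoxymethoxy)-6-methylphenyl]ethyl}-4-methoxy-2H-pyran-2-one, via lithium dienolate 6 (not isolated)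
Conditions: LiN(iPr)2 (1.1 equiv), THF, −78 °C; then 3, −78 °C; AcOH quench at −78 °C
Reagents that add atoms: lithium diisopropylamide LiN(iPr)2, [Li]N(C(C)C)C(C)C (lithium of 6 only)
Why: With C3 blocked by chlorine the amide base should remove a proton from the C6 methyl group to give the extended dienolate, which adds through its terminal carbon to the aldehyde in a vinylogous aldol addition; the new carbinol centre forms without control (racemate) and is erased in step 5.

**Step 5**
Reactants: 7 rac-3-chloro-6-{2-hydroxy-2-[2-methoxy-4-(methoxymethoxy)-6-methylphenyl]ethyl}-4-methoxy-2H-pyran-2-one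
Product: 8 3-chloro-4-methoxy-6-{2-[2-methoxy-4-(methoxymethoxy)-6-methylphenyl]-2-oxoethyl}-2H-pyran-2-one
Conditions: Dess–Martin periodinane (1.2 equiv), pyridine, CH2Cl2, 0 °C to rt
Reagents that add atoms: none
Why: Dess–Martin oxidation of the secondary benzylic alcohol under pyridine-buffered, non-acidic conditions should give the aryl ketone without ionising the electron-rich benzylic position (dehydration to the styrylpyrone) and without touching the MOM acetal.

**Step 6**
Reactants: 8 3-chloro-4-methoxy-6-{2-[2-methoxy-4-(methoxymethoxy)-6-methylphenyl]-2-oxoethyl}-2H-pyran-2-one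
Product: 10 (3-chloro-2,6-dihydroxy-4-methoxyphenyl)[2-methoxy-4-(methoxymethoxy)-6-methylphenyl]methanone, via open-chain methyl ester 9 (not isolated)
Conditions: Mg(OMe)2 (5 equiv), MeOH, reflux, N2; then cold 1 M HCl to pH 3
Reagents that add atoms: magnesium methoxide Mg(OMe)2, CO[Mg]OC (methoxy group of 9 only)
Why: Methoxide should add to the lactone carbonyl, which the C3 chlorine makes more electrophilic, and open the ring to ester 9, a 3,5,7-triketo ester whose C3 carbonyl is locked as the methyl enol ether and whose 5,7-diketone is held as a magnesium chelate. The chelated carbanion at the former side-chain CH2 (future C1) then attacks the ester carbon (future C2) in a 6-exo-trig Claisen closure, methoxide leaves, and enolisation of the resulting dione gives ring A, so the step is a net isomerisation driven by aromatisation. The closest known reaction type is the Mg(OMe)2-mediated conversion of 6-(2-oxoalkyl)-2-pyrones and the corresponding triketo esters into acylphloroglucinols, here extended to a 3-chloro-4-methoxy pyrone. No stereocentre is formed, and the Z geometry of the C(Cl)=C(OMe) bond inherited from the ring keeps the ester and the diketone chain on the same side, while any isomerised material can return through the push-pull dienolate because only the Z form can close. The selectivity needed is Claisen closure over the aldol closure that leads to resorcylates, and the substrate secures it because the carbon that would have to act as the aldol nucleophile (pyrone C3) is a fully substituted, chlorinated enol-ether carbon with no proton to lose, while magnesium chelation restrains retro-Claisen cleavage of the diketone.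

**Step 7**
Reactants: 10 (3-chloro-2,6-dihydroxy-4-methoxyphenyl)[2-methoxy-4-(methoxymethoxy)-6-methylphenyl]methanone
Product: 11 (3-chloro-2-hydroxy-4,6-dimethoxyphenyl)[2-methoxy-4-(methoxymethoxy)-6-methylphenyl]methanone
Conditions: NaH (2.2 equiv), DMF, 0 °C; Me2SO4 (1.0 equiv), −20 to 0 °C; AcOH quench
Reagents that add atoms: dimethyl sulfate, COS(=O)(=O)OC
Why: In the fully formed bis-phenoxide the C6 oxygen is both the more basic one (no ortho chlorine) and the less hindered one, so one equivalent of the hard electrophile should O-methylate there (Williamson ether synthesis) and leave the C2 phenoxide, flanked by Cl and the carbonyl; under mono-deprotonation with carbonate the more acidic C2-OH would be ionised first and oppose the steric preference.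

**Step 8**
Reactants: 11 (3-chloro-2-hydroxy-4,6-dimethoxyphenyl)[2-methoxy-4-(methoxymethoxy)-6-methylphenyl]methanone
Product: 12 (3-chloro-2-hydroxy-4,6-dimethoxyphenyl)(4-hydroxy-2-methoxy-6-methylphenyl)methanone
Conditions: conc. HCl (cat.), MeOH, 40 °C
Reagents that add atoms: none
Why: Acid-catalysed acetal exchange with methanol should cleave the MOM ether as dimethoxymethane, while the aryl methyl ethers, the aryl chloride and the diaryl ketone are stable to dilute acid.

**Compound list**
1 | 2,4-dihydroxy-6-methylbenzaldehyde | Cc1cc(O)cc(O)c1C=O | starting material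
2 | 2-hydroxy-4-(methoxymethoxy)-6-methylbenzaldehyde | COCOc1cc(C)c(C=O)c(O)c1 | intermediate
3 | 2-methoxy-4-(methoxymethoxy)-6-methylbenzaldehyde | COCOc1cc(C)c(C=O)c(OC)c1 | intermediate
4 | 4-methoxy-6-methyl-2H-pyran-2-one | COC1=CC(=O)OC(C)=C1 | starting material
5 | 3-chloro-4-methoxy-6-methyl-2H-pyran-2-one | COC1=C(Cl)C(=O)OC(C)=C1 | intermediate
6 | lithium 3-chloro-4-methoxy-6-methylidene-6H-pyran-2-olate (lithium dienolate of 5, not isolated) | C=C1C=C(OC)C(Cl)=C(O[Li])O1 | intermediate
7 | rac-3-chloro-6-{2-hydroxy-2-[2-methoxy-4-(methoxymethoxy)-6-methylphenyl]ethyl}-4-methoxy-2H-pyran-2-one | COC1=C(Cl)C(=O)OC(CC(O)c2c(C)cc(OCOC)cc2OC)=C1 | intermediate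
8 | 3-chloro-4-methoxy-6-{2-[2-methoxy-4-(methoxymethoxy)-6-methylphenyl]-2-oxoethyl}-2H-pyran-2-one | COC1=C(Cl)C(=O)OC(CC(=O)c2c(C)cc(OCOC)cc2OC)=C1 | intermediate
9 | methyl (2Z)-2-chloro-3-methoxy-7-[2-methoxy-4-(methoxymethoxy)-6-methylphenyl]-5,7-dioxohept-2-enoate (present as its magnesium enolate, not isolated) | COC(=O)/C(Cl)=C(/OC)CC(=O)CC(=O)c1c(C)cc(OCOC)cc1OC | intermediate
10 | (3-chloro-2,6-dihydroxy-4-methoxyphenyl)[2-methoxy-4-(methoxymethoxy)-6-methylphenyl]methanone | COCOc1cc(C)c(C(=O)c2c(O)cc(OC)c(Cl)c2O)c(OC)c1 | intermediate
11 | (3-chloro-2-hydroxy-4,6-dimethoxyphenyl)[2-methoxy-4-(methoxymethoxy)-6-methylphenyl]methanone | COCOc1cc(C)c(C(=O)c2c(OC)cc(OC)c(Cl)c2O)c(OC)c1 | intermediate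
12 | (3-chloro-2-hydroxy-4,6-dimethoxyphenyl)(4-hydroxy-2-methoxy-6-methylphenyl)methanone | COc1cc(OC)c(C(=O)c2c(C)cc(O)cc2OC)c(O)c1Cl | target

**Total step count:** 8
**Longest linear sequence:** 7 steps (steps 1, 2, 4, 5, 6, 7, 8, from compound 1)

**Steps most likely to fail**

1. Step 6 (key step). The pyrone, deprotonated at its side-chain CH2, may resist attack by methoxide. The opened chain may close through the enolate oxygen onto the enol-ether carbon with loss of methoxide, giving a 4-pyranone. The diketone may fragment by retro-Claisen cleavage before carbon–carbon closure. The fallback abandons ring construction and attaches a preformed ring A. It sets out from aldehyde 3, which would be oxidised (NaClO2, NaH2PO4, 2-methyl-2-butene, t-BuOH/water; Pinnick oxidation) to 2-methoxy-4-(methoxymethoxy)-6-methylbenzoic acid F1. The acid would be esterified with purchased 2-chloro-3,5-dimethoxyphenol (EDC·HCl, DMAP, CH2Cl2) to 2-chloro-3,5-dimethoxyphenyl 2-methoxy-4-(methoxymethoxy)-6-methylbenzoate F2. A Fries rearrangement with TiCl4 in 1,2-dichloroethane should move the hindered aroyl group to the only free ortho position of the phenol (the other ortho carbon carries chlorine) and at the same time strip the MOM ether, so the fallback comes back to the route at the target 12.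

2. Step 7. Methylation may go to the oxygen next to chlorine, may run on to the dimethyl ether, or may take place on carbon at C5 of the electron-rich bis-phenoxide. The fallback replaces selective ether formation by selective ether cleavage. It sets out from diol 10, which would be methylated exhaustively (excess Me2SO4, K2CO3, acetone, reflux) to (3-chloro-2,4,6-trimethoxyphenyl)[2-methoxy-4-(methoxymethoxy)-6-methylphenyl]methanone F3. Treatment with BCl3 in CH2Cl2 from −78 to 0 °C should then cleave the MOM ether and the most congested carbonyl-chelated methoxy group (the C2 methoxy group, squeezed between Cl and the ketone). The fallback comes back to the route at the target 12.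

3. Step 4. The lithiated pyrone may condense with itself, the hindered alkoxide may revert by retro-aldol on warming, or the adduct may dehydrate to the styrylpyrone. The fallback avoids the strongly basic dienolate. It sets out from chloropyrone 5, which would be brominated at the methyl group under radical conditions (NBS, AIBN, PhCF3, reflux) to 6-(bromomethyl)-3-chloro-4-methoxy-2H-pyran-2-one F4. Activated zinc dust in THF in the presence of aldehyde 3 (Barbier-type vinylogous Reformatsky addition) should then give the carbinol under nearly neutral conditions. The fallback comes back to the route at alcohol 7.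

**Further compounds**
F1 | step 6 | 2-methoxy-4-(methoxymethoxy)-6-methylbenzoic acid | COCOc1cc(C)c(C(=O)O)c(OC)c1
F2 | step 6 | 2-chloro-3,5-dimethoxyphenyl 2-methoxy-4-(methoxymethoxy)-6-methylbenzoate | COCOc1cc(C)c(C(=O)Oc2cc(OC)cc(OC)c2Cl)c(OC)c1
F3 | step 7 | (3-chloro-2,4,6-trimethoxyphenyl)[2-methoxy-4-(methoxymethoxy)-6-methylphenyl]methanone | COCOc1cc(C)c(C(=O)c2c(OC)cc(OC)c(Cl)c2OC)c(OC)c1
F4 | step 4 | 6-(bromomethyl)-3-chloro-4-methoxy-2H-pyran-2-one | COC1=C(Cl)C(=O)OC(CBr)=C1
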